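(The numbers were chosen freely; the flask was simulated.)

Read at the outlet of a tank or at the end of the closed flask, the share of target depends on how much substrate stood beside intermediate A while intermediate A waited to move on.

in all of them: substrate 11 mM
- grey: one stirred flow tank at steady state, fed with the mixture as stated, mean residence time 90.0 h
- green: one stirred flow tank at steady state, fed with the mixture as stated, mean residence time 30 h
- blue: a closed flask charged with all of it at once and left for 30 h; time 30 h

- the set-up with the highest share of target in all that became target or side product A or side product B, at the outlet or at the end ("none" if the first two lie within 2 percentage points) (grey / green / blue / none)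
- share of target in all that became target or side product A or side product B, at the outlet or at the end, grey
- share of target in all that became target or side product A or side product B, at the outlet or at the end, green
- share of target in all that became target or side product A or side product B, at the outlet or at the end, blue

- in percentages every species weighs as the substrate in it: one side product B counts as two
- the stated concentrations are those of everything mixed, before any reaction; amounts are the same in each set-up
- run time (blue): 30 h

    substrate → intermediate A (k1 = 1.0 × 10⁻⁵ s⁻¹)
    intermediate A ⇌ intermediate B (K2 = 1.5, k2 = 1.8 × 10⁻⁵ s⁻¹)
    intermediate B ⇌ intermediate C (K3 = 4.6, k3 = 2.1 × 10⁻⁵ s⁻¹)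
    intermediate B → target (k4 = 1.9 × 10⁻⁵ s⁻¹)
    intermediate C → intermediate D (k5 = 2.3 × 10⁻⁴ s⁻¹)
    intermediate D → side product A (k6 = 2.4 × 10⁻⁴ s⁻¹)
    substrate + intermediate A → side product B (k7 = 0.0015 M⁻¹ s⁻¹)

Substrate turns first-order into intermediate A, which passes reversibly to intermediate B. Intermediate B gives target, or passes to intermediate C and on through intermediate D to side product A. Substrate and intermediate A together give side product B, which weighs double.

Intermediate C goes on faster than it returns, so target takes a part f = 47.5% of what leaves intermediate B. Some intermediate B falls back, so intermediate A moves forward with a net constant k_f = 1.38 × 10⁻⁵ s⁻¹. The bimolecular step is pseudo-first-order in intermediate A at substrate level s, and its doubled weight equals the forward flow at 4.62 mM, the break-even substrate s_e, which is k_f over twice the bimolecular constant. My reckoning for the share y of target is therefore y = f·s_e/(s_e + s).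

Substrate balances, with washout counted beside k_f, give s = 2.30 mM in grey and 4.71 mM in green. In blue the falling curve is replaced by its time mean under the first-order loss, 6.73 mM. The shares come to 31.7% for grey, 23.5% for green and 19.3% for blue, so grey leads.

The forecast named grey, with 31.6%, 22.1% and 20.2% in that order, holding that “the long-residence tank, which holds substrate lowest, suppresses side product B best”.

The simulation gives 31.7%, 22.1% and 19.6%, with grey best; my green figure stands 1.4 percentage points high.

In blue, at the charged substrate, intermediate A has a half-life of 11 h by its forward step alone and 12 h by the bimolecular step. Those two times are close, and the charge 11 mM stands above s_e. Read backward, the rule needs an effective substrate level of 6.58 mM for the blue share. The blue flask left to 300 h reads 29.6%, for which the same rule needs an effective substrate level of 2.79 mM.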